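**Plan**

- Retrosynthesis: the four methoxymethyl acetals and the C3–OMe bond come off first (3-methyl ether ← flavonol ← C3–H flavone), then ring C is cut at C4a–C4, C4–C3 and O1–C2.
- Enabling feature: C4 is a ketone carbon between arene carbon C4a of ring A and alkene carbon C3 of ring C, and O1 sits on the neighbouring arene carbon C8a. C4 can therefore enter as carbon monoxide between an ortho-iodophenol (ring A) and a terminal arylacetylene (C3, C2 and ring B).
- Forward: the ring B alkyne is built from 4-bromophenol (ortho-prenylation, formylation, Dakin oxidation, acetal protection, alkynylation); the ring A iodophenol comes from phloroglucinol in two steps.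
- Ring C is the only ring made. It closes in the three-component carbonylative coupling; C3 is then hydroxylated and methylated and the acetals are cleaved.
- Stereochemistry: the target has no stereocentre and its side-chain alkene carries two identical methyl groups, so nothing needs control.

Key step: step 9

Remark: all phenols that must survive to the end are carried as methoxymethyl (MOM) ethers, which tolerate amines, palladium catalysis and LiN(i-Pr)2 and leave under dilute acid.

**Route**

Step 1
Reactants: 1 4-bromophenol; 2 prenyl bromide (1-bromo-3-methylbut-2-ene)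
Product: 3 4-bromo-2-(3-methylbut-2-enyl)phenol
Conditions: NaH, toluene, 0 °C to rt
Reagents that add atoms: none
Why: C-alkylation of the sodium phenoxide as a tight ion pair in a non-polar solvent (Claisen-type ortho-C-allylation) should place the prenyl group, through its CH2 terminus, next to oxygen, the para position being blocked by bromine.

Step 2
Reactants: 3 4-bromo-2-(3-methylbut-2-enyl)phenol
Product: 4 5-bromo-2-hydroxy-3-(3-methylbut-2-enyl)benzaldehyde
Conditions: MgCl2, Et3N, (CH2O)n, MeCN, reflux
Reagents that add atoms: paraformaldehyde (source of formaldehyde), C=O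
Why: Magnesium-mediated ortho-formylation (Casnati–Skattebøl reaction): the magnesium phenoxide should deliver formaldehyde to the only free ortho position and a second formaldehyde should oxidise the benzylic alkoxide by hydride transfer, with the aryl bromide and prenyl alkene inert.

Step 3
Reactants: 4 5-bromo-2-hydroxy-3-(3-methylbut-2-enyl)benzaldehyde
Product: 6 5-bromo-3-(3-methylbut-2-enyl)benzene-1,2-diol, via aryl formate 5 (not isolated)
Conditions: 30% H2O2, NaOH, THF–H2O, 0 °C to rt, under N2; dilute HCl work-up
Reagents that add atoms: hydrogen peroxide, OO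
Why: Dakin oxidation: hydroperoxide adds to the aldehyde, the electron-rich aryl group migrates to oxygen to give formate 5, and hydroxide cleaves it; nucleophilic alkaline H2O2 should not epoxidise the unactivated prenyl alkene.

Step 4
Reactants: 6 5-bromo-3-(3-methylbut-2-enyl)benzene-1,2-diol
Product: 7 5-bromo-1,2-bis(methoxymethoxy)-3-(3-methylbut-2-enyl)benzene
Conditions: MOMCl (3 equiv), i-Pr2NEt, CH2Cl2, 0 °C to rt
Reagents that add atoms: chloromethyl methyl ether (MOMCl), COCCl
Why: Williamson-type O-alkylation of both phenols with the reactive α-chloro ether should be clean because no other nucleophilic site is present.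

Step 5
Reactants: 7 5-bromo-1,2-bis(methoxymethoxy)-3-(3-methylbut-2-enyl)benzene; 8 trimethylsilylacetylene
Product: 9 {[3,4-bis(methoxymethoxy)-5-(3-methylbut-2-enyl)phenyl]ethynyl}trimethylsilane
Conditions: PdCl2(PPh3)2 (3 mol %), CuI (5 mol %), Et3N–DMF, 80 °C, sealed tube
Reagents that add atoms: none
Why: Sonogashira coupling: zerovalent palladium inserts into the C–Br bond and the copper acetylide of 8 is transferred; heating is planned because the aryl bromide is electron-rich, and the silyl group prevents double coupling.

Step 6
Reactants: 9 {[3,4-bis(methoxymethoxy)-5-(3-methylbut-2-enyl)phenyl]ethynyl}trimethylsilane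
Product: 10 5-ethynyl-1,2-bis(methoxymethoxy)-3-(3-methylbut-2-enyl)benzene
Conditions: K2CO3 (cat.), MeOH–THF, rt
Reagents that add atoms: none
Why: Base-catalysed methanolysis of the alkynyl C–Si bond (protodesilylation) should free the terminal alkyne without touching the acetals or the prenyl group.

Step 7
Reactants: 11 phloroglucinol (benzene-1,3,5-triol)
Product: 12 3,5-bis(methoxymethoxy)phenol
Conditions: MOMCl (2 equiv), i-Pr2NEt, DMF–CH2Cl2, 0 °C to rt
Reagents that add atoms: chloromethyl methyl ether (MOMCl), COCCl
Why: Statistical Williamson-type O-alkylation of three equivalent hydroxyls: with two equivalents of the chloro ether the bis-acetal should be the main fraction, separable by chromatography from the mono- and tris-acetals, which can be recycled by acid hydrolysis.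

Step 8
Reactants: 12 3,5-bis(methoxymethoxy)phenol
Product: 13 2-iodo-3,5-bis(methoxymethoxy)phenol
Conditions: I2 (1 equiv), NaHCO3, THF–H2O, 0 °C
Reagents that add atoms: iodine, II
Why: Electrophilic aromatic iodination of the phenoxide: the two equivalent positions ortho to the hydroxyl should be attacked in preference to the position flanked by both bulky acetal groups, and the bicarbonate buffer keeps the acetals intact.

Step 9
Reactants: 13 2-iodo-3,5-bis(methoxymethoxy)phenol; 10 5-ethynyl-1,2-bis(methoxymethoxy)-3-(3-methylbut-2-enyl)benzene; 14 carbon monoxide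
Product: 17 5,7-bis(methoxymethoxy)-2-[3,4-bis(methoxymethoxy)-5-(3-methylbut-2-enyl)phenyl]chromen-4-one, via ynone 15 (not isolated), via enaminone 16 (not isolated)
Conditions: CO (5 bar), PdCl2(PPh3)2 (5 mol %), Et2NH, 100 °C, no copper
Reagents that add atoms: none
Why: PdCl2(PPh3)2 is reduced in the flask to zerovalent palladium, which inserts into the C–I bond of 13; CO insertion gives the aroylpalladium iodide, and amine-assisted transfer of the acetylide of 10 followed by reductive elimination forms C4a–C4 and C4–C3 in ynone 15. Diethylamine then adds to the ynone at C2 to give enaminone 16, and the ortho-hydroxyl closes ring C at O1–C2 by a 6-endo-trig addition–elimination that returns the amine. The closest known reaction type is the palladium-catalysed carbonylative Sonogashira annulation of ortho-iodophenols with terminal arylacetylenes in secondary amines, which gives flavones. No stereocentre is formed. Two selectivities are needed: CO insertion must outrun direct alkynylation, which the absence of copper, the CO pressure and the ready acyl migration of the electron-rich, doubly ortho-substituted aryl group should secure; and six-membered closure must beat 5-exo closure to the aurone, which the prior amine addition should secure because the enaminone is electrophilic only at C2.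

Step 10
Reactants: 17 5,7-bis(methoxymethoxy)-2-[3,4-bis(methoxymethoxy)-5-(3-methylbut-2-enyl)phenyl]chromen-4-one
Product: 20 3-hydroxy-5,7-bis(methoxymethoxy)-2-[3,4-bis(methoxymethoxy)-5-(3-methylbut-2-enyl)phenyl]chromen-4-one, via 3-lithioflavone 18 (not isolated), via flavon-3-ylboronate 19 (not isolated)
Conditions: LiN(i-Pr)2 (3 equiv), THF, −78 °C; B(OMe)3, −78 °C to rt; AcOH, 30% H2O2, 0 °C to rt
Reagents that add atoms: hydrogen peroxide, OO
Why: Carbonyl-directed deprotonation at C3 (the only vinylic C–H next to the C4 carbonyl), trapping as the borate and oxidative 1,2-migration from boron to oxygen (organoborane oxidation) is the established flavone-to-flavonol sequence; at −78 °C the amide base should not touch the arene C–H bonds or the benzylic–allylic CH2, and H2O2 should spare the prenyl alkene.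

Step 11
Reactants: 20 3-hydroxy-5,7-bis(methoxymethoxy)-2-[3,4-bis(methoxymethoxy)-5-(3-methylbut-2-enyl)phenyl]chromen-4-one
Product: 21 3-methoxy-5,7-bis(methoxymethoxy)-2-[3,4-bis(methoxymethoxy)-5-(3-methylbut-2-enyl)phenyl]chromen-4-one
Conditions: MeI, K2CO3, acetone, reflux
Reagents that add atoms: iodomethane, CI
Why: Williamson ether synthesis on the only free hydroxyl, the acidic 3-OH of the flavonol, should give the 3-methyl ether selectively.

Step 12
Reactants: 21 3-methoxy-5,7-bis(methoxymethoxy)-2-[3,4-bis(methoxymethoxy)-5-(3-methylbut-2-enyl)phenyl]chromen-4-one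
Product: 22 uralenol 3-methyl ether, 2-[3,4-dihydroxy-5-(3-methylbut-2-enyl)phenyl]-5,7-dihydroxy-3-methoxychromen-4-one
Conditions: 3 M aq. HCl–MeOH (1:4), 40 °C
Reagents that add atoms: none
Why: Acid-catalysed transacetalisation of the four aryl methoxymethyl ethers with methanol releases the phenols and dimethoxymethane; dilute acid and mild temperature are chosen so that acid-promoted cyclisation of the prenyl chain onto the neighbouring 4'-hydroxyl should stay slow, and the 3-methyl ether is inert.

**Compound list**

1 | 4-bromophenol | Oc1ccc(Br)cc1 | starting material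
2 | prenyl bromide (1-bromo-3-methylbut-2-ene) | CC(C)=CCBr | starting material
3 | 4-bromo-2-(3-methylbut-2-enyl)phenol | CC(C)=CCc1cc(Br)ccc1O | intermediate
4 | 5-bromo-2-hydroxy-3-(3-methylbut-2-enyl)benzaldehyde | CC(C)=CCc1cc(Br)cc(C=O)c1O | intermediate
5 | 5-bromo-2-hydroxy-3-(3-methylbut-2-enyl)phenyl formate | CC(C)=CCc1cc(Br)cc(OC=O)c1O | intermediate
6 | 5-bromo-3-(3-methylbut-2-enyl)benzene-1,2-diol | CC(C)=CCc1cc(Br)cc(O)c1O | intermediate
7 | 5-bromo-1,2-bis(methoxymethoxy)-3-(3-methylbut-2-enyl)benzene | COCOc1cc(Br)cc(CC=C(C)C)c1OCOC | intermediate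
8 | trimethylsilylacetylene | C#C[Si](C)(C)C | starting material
9 | {[3,4-bis(methoxymethoxy)-5-(3-methylbut-2-enyl)phenyl]ethynyl}trimethylsilane | COCOc1cc(C#C[Si](C)(C)C)cc(CC=C(C)C)c1OCOC | intermediate
10 | 5-ethynyl-1,2-bis(methoxymethoxy)-3-(3-methylbut-2-enyl)benzene | C#Cc1cc(OCOC)c(OCOC)c(CC=C(C)C)c1 | intermediate
11 | phloroglucinol | Oc1cc(O)cc(O)c1 | starting material
12 | 3,5-bis(methoxymethoxy)phenol | COCOc1cc(O)cc(OCOC)c1 | intermediate
13 | 2-iodo-3,5-bis(methoxymethoxy)phenol | COCOc1cc(O)c(I)c(OCOC)c1 | intermediate
14 | carbon monoxide | [C-]#[O+] | starting material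
15 | 1-[2-hydroxy-4,6-bis(methoxymethoxy)phenyl]-3-[3,4-bis(methoxymethoxy)-5-(3-methylbut-2-enyl)phenyl]prop-2-yn-1-one | COCOc1cc(O)c(C(=O)C#Cc2cc(OCOC)c(OCOC)c(CC=C(C)C)c2)c(OCOC)c1 | intermediate
16 | (E)-3-(diethylamino)-1-[2-hydroxy-4,6-bis(methoxymethoxy)phenyl]-3-[3,4-bis(methoxymethoxy)-5-(3-methylbut-2-enyl)phenyl]prop-2-en-1-one (geometry erased on ring closure) | CCN(CC)/C(=C/C(=O)c1c(O)cc(OCOC)cc1OCOC)c1cc(OCOC)c(OCOC)c(CC=C(C)C)c1 | intermediate
17 | 5,7-bis(methoxymethoxy)-2-[3,4-bis(methoxymethoxy)-5-(3-methylbut-2-enyl)phenyl]chromen-4-one | COCOc1cc(OCOC)c2c(c1)oc(-c1cc(OCOC)c(OCOC)c(CC=C(C)C)c1)cc2=O | intermediate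
18 | 3-lithio-5,7-bis(methoxymethoxy)-2-[3,4-bis(methoxymethoxy)-5-(3-methylbut-2-enyl)phenyl]chromen-4-one | [Li]c1c(-c2cc(OCOC)c(OCOC)c(CC=C(C)C)c2)oc2cc(OCOC)cc(OCOC)c2c1=O | intermediate
19 | dimethyl {5,7-bis(methoxymethoxy)-2-[3,4-bis(methoxymethoxy)-5-(3-methylbut-2-enyl)phenyl]-4-oxochromen-3-yl}boronate (from the lithium borate on acidification) | COB(OC)c1c(-c2cc(OCOC)c(OCOC)c(CC=C(C)C)c2)oc2cc(OCOC)cc(OCOC)c2c1=O | intermediate
20 | 3-hydroxy-5,7-bis(methoxymethoxy)-2-[3,4-bis(methoxymethoxy)-5-(3-methylbut-2-enyl)phenyl]chromen-4-one | Oc1c(-c2cc(OCOC)c(OCOC)c(CC=C(C)C)c2)oc2cc(OCOC)cc(OCOC)c2c1=O | intermediate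
21 | 3-methoxy-5,7-bis(methoxymethoxy)-2-[3,4-bis(methoxymethoxy)-5-(3-methylbut-2-enyl)phenyl]chromen-4-one | COc1c(-c2cc(OCOC)c(OCOC)c(CC=C(C)C)c2)oc2cc(OCOC)cc(OCOC)c2c1=O | intermediate
22 | uralenol 3-methyl ether, 2-[3,4-dihydroxy-5-(3-methylbut-2-enyl)phenyl]-5,7-dihydroxy-3-methoxychromen-4-one | COc1c(-c2cc(O)c(O)c(CC=C(C)C)c2)oc2cc(O)cc(O)c2c1=O | target

**Step count and risks**

Total step count: 12. Longest linear sequence: 10 steps (steps 1–6, then 9–12); the ring A branch (steps 7–8) joins at step 9.

Steps most likely to fail:

Step 9. With the free phenol and a nucleophilic amine present throughout the hot palladium cycle, three processes can divert material. Uncarbonylated alkynylation followed by closure gives a benzofuran, 5-exo closure of the ynone gives an aurone, and diethylamine can capture the aroylpalladium species as an amide. The fallback separates bond formation from ring closure and masks the phenol. It sets out from 13, which is acetylated (Ac2O, pyridine, rt) to 2-iodo-3,5-bis(methoxymethoxy)phenyl acetate F1. Carbonylative Sonogashira coupling of F1 with 10 and 14 under mild, non-nucleophilic conditions (CO 1 atm, PdCl2(PPh3)2, Et3N, THF, rt to 40 °C) should give the isolable ynone 2-{3-[3,4-bis(methoxymethoxy)-5-(3-methylbut-2-enyl)phenyl]prop-2-ynoyl}-3,5-bis(methoxymethoxy)phenyl acetate F2. Treating F2 with Et2NH in EtOH at rt to 50 °C should remove the acetate by aminolysis, giving 15. The amine then adds to C2 to form 16 and six-membered closure follows. The sequence comes back to the route at 17.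

Step 8. Iodination may occur at the position para to the hydroxyl, between the two acetal oxygens, or run on to di-iodination, and the wrong regioisomer cannot cyclise. The fallback replaces electrophilic substitution by directed ortho-metalation. It sets out from 12, which is carbamoylated (Et2NCOCl, K2CO3, MeCN, reflux) to 3,5-bis(methoxymethoxy)phenyl N,N-diethylcarbamate F3. Lithiation with s-BuLi and TMEDA in THF at −78 °C should occur between the carbamate, the strongest oxygen director, and the adjacent acetal. An I2 quench then gives 2-iodo-3,5-bis(methoxymethoxy)phenyl N,N-diethylcarbamate F4. Hydrolysis of the carbamate (NaOH, EtOH, reflux), which the acetals and the aryl iodide should tolerate, comes back to the route at 13.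

Step 1. The ambident phenoxide may alkylate at oxygen, take up a second prenyl group, or give mixtures that are hard to separate. The fallback forms the C–C bond by a sigmatropic shift instead of direct C-alkylation. It sets out from 1, which is O-allylated at the tertiary terminus with methyl 2-methylbut-3-en-2-yl carbonate under Pd(PPh3)4 catalysis (THF, 0 °C) to give 1-bromo-4-[(2-methylbut-3-en-2-yl)oxy]benzene F5. Aromatic Claisen rearrangement of F5 (N,N-diethylaniline, 130 °C) transfers the chain to the ortho carbon with allylic inversion and should give the normal prenyl phenol, coming back to the route at 3.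

**Further compounds**

F1 | step 9 | 2-iodo-3,5-bis(methoxymethoxy)phenyl acetate | CC(=O)Oc1cc(OCOC)cc(OCOC)c1I
F2 | step 9 | 2-{3-[3,4-bis(methoxymethoxy)-5-(3-methylbut-2-enyl)phenyl]prop-2-ynoyl}-3,5-bis(methoxymethoxy)phenyl acetate | CC(=O)Oc1cc(OCOC)cc(OCOC)c1C(=O)C#Cc1cc(OCOC)c(OCOC)c(CC=C(C)C)c1
F3 | step 8 | 3,5-bis(methoxymethoxy)phenyl N,N-diethylcarbamate | CCN(CC)C(=O)Oc1cc(OCOC)cc(OCOC)c1
F4 | step 8 | 2-iodo-3,5-bis(methoxymethoxy)phenyl N,N-diethylcarbamate | CCN(CC)C(=O)Oc1cc(OCOC)cc(OCOC)c1I
F5 | step 1 | 1-bromo-4-[(2-methylbut-3-en-2-yl)oxy]benzene | C=CC(C)(C)Oc1ccc(Br)cc1
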